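**Strategy.** The dearomatised acylphloroglucinol ring (ring C) is closed last on a caryophyllene-fused dihydropyran, by joining its ring ketone carbon to the neighbouring quaternary CMe2 carbon. One Danheiser-type cascade does this: a dihydropyran-3-carbonyl chloride bearing a 2-isopropyl group is dehydrochlorinated to a vinylketene, which adds ethoxyacetylene; the strained spiro-cyclobutenone opens to a dienylketene, and 6π electrocyclisation bonds the ketene carbon to the isopropylidene carbon, so the former carboxyl carbon moves from the pyran carbon to the CMe2 carbon. The step exploits the gem-dimethyl carbon of ring C, between the ring ketone and the pyran enol-ether carbon: it cannot tautomerise, so the benzannulation stops at the cyclohexa-2,4-dienone of the target. The precursor is a hetero-Diels–Alder adduct of (−)-β-caryophyllene.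

Key step: step 3

Locants: terpene carbons keep caryophyllane numbers (C1/C9 cyclobutane fusion, C4 bearing CH3, C5 its CH neighbour, C8 bearing the exocyclic CH2). Ring B is the dihydropyran O1'–C2'=C3'–C4'H2–C5–C4. Ring C is C2'–C3'–C5'–C6'–C7'–C8' (C7' ring ketone carbon, C8' CMe2 carbon). All fused compounds are (1R,4S,5R,9S) with 4-CH3 and 5-H trans.

Remark: the face of the caryophyllene alkene that reacts in step 1 is governed by the ring conformers and not by a reagent, so the (4S,5R) adduct is taken as one of two separable diastereomers.

Step 1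
Reactants: 1 methyl 4-methyl-3-oxopentanoate; 2 paraformaldehyde; 3 (−)-β-caryophyllene
Product: 5 ring-B methyl ester (2'-isopropyl and 3'-CO2CH3 on the C2'=C3' enol ether; 1R,4S,5R,9S), via oxadiene 4 (not isolated)
Conditions: cat. piperidine/AcOH, 3 (3 equiv), slow addition of 1, 1,4-dioxane, 80 °C; chromatography
Reagents that add atoms: none
Why: Domino Knoevenagel/hetero-Diels–Alder reaction: 1 and formaldehyde give the 1-oxadiene 4, whose ketone C=O and methylene add with inverse electron demand to the strained endocyclic E-alkene of 3 (oxygen to the more substituted C4, CH2 to C5; the exocyclic alkene is far less reactive), the suprafacial addition fixing 4-CH3 and 5-H trans and the alkene face being set by the ring conformer of 3, so that the required (4S,5R) adduct (from the ββ conformer) should form beside its (4R,5S) diastereomer, which is expected to predominate and is removed by chromatography at this cheap stage.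

Step 2
Reactants: 5 ring-B methyl ester
Product: 7 ring-B 3'-carboxylic acid, via lithium carboxylate 6 (not isolated)
Conditions: LiOH·H2O, THF/MeOH/H2O, 60 °C; then cold 1 M HCl to pH 3
Reagents that add atoms: lithium hydroxide, [Li+].[OH-]
Why: Saponification (BAc2) of the vinylogous carbonate ester, slow but clean because nothing else in 5 reacts with hydroxide, and the short cold acidification leaves the acceptor-substituted enol ether and the stereocenters untouched.

Step 3
Reactants: 7 ring-B 3'-carboxylic acid; 8 ethoxyacetylene
Product: 13 5'-ethoxy dienone (ring C closed: 5'-OEt, 6'-H, 7'-oxo, 8',8'-dimethyl), via acid chloride 9 (not isolated), via vinylketene 10 (not isolated), via spiro-cyclobutenone 11 (not isolated), via dienylketene 12 (not isolated)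
Conditions: 1-chloro-N,N,2-trimethylprop-1-en-1-amine (1.05 equiv), CH2Cl2, 0→23 °C; then 8 (3 equiv), Et3N (1.5 equiv), toluene, 23→60 °C, sealed tube; concentrate; toluene, 110 °C
Reagents that add atoms: none
Why: The chloroenamine gives acid chloride 9 without free HCl, Et3N removes its only γ-hydrogen (the isopropyl methine; 9 has no α-hydrogen) to give the alkoxyvinylketene 10, the ketene C=C adds ethoxyacetylene in a [2+2] cycloaddition to spiro-cyclobutenone 11, strain-releasing conrotatory 4π opening gives dienylketene 12, and disrotatory 6π electrocyclisation bonds the ketene carbon C7' to the isopropylidene carbon C8'. The closest known reaction type is the Danheiser benzannulation of a vinylketene with an alkoxyalkyne, ending here like the thermal closure of dienylketenes to 6,6-dimethylcyclohexa-2,4-dienones (the reverse of the Barton–Quinkert photo-opening) because the CMe2 terminus cannot tautomerise to a phenol. Two rings are closed, the transient four-membered ring by ketene–alkyne [2+2] cycloaddition and ring C by 6π electrocyclisation of the dienylketene. No stereocenter is created in 13: the spiro carbon of 11 is transient and returns to sp2, and C1, C4, C5 and C9 are not involved. The step needs the regiochemistry of the [2+2] addition and the inward rotation of the alkenyl arm on ring opening: the first is fixed by the polarity of the ynol ether (its nucleophilic CH carbon bonds to the ketene carbonyl carbon, its O-bearing carbon to C3'), the second by the reversibility of the cyclobutenone opening, which returns the unproductive dienylketene isomer to 11 while only (E)-12 is drained by cyclisation.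

Step 4
Reactants: 13 5'-ethoxy dienone
Product: 15 5'-hydroxy dienone (enol of the 5',7'-dione), via sodium enolate 14 (not isolated)
Conditions: 2 M aq. NaOH, EtOH, 70 °C; then cold dilute HCl to pH 4
Reagents that add atoms: sodium hydroxide, [Na+].[OH-]
Why: Vinylogous ester hydrolysis by conjugate addition–elimination: hydroxide adds to C5' (β to the C7' ketone and far less hindered than C2', which is flanked by the quaternary C8'), ethoxide leaves, and the delocalised enolate 14 is inert to further attack, while the exocyclic alkene, ring B and all stereocenters are stable to base.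

Step 5
Reactants: 15 5'-hydroxy dienone; 16 (S)-2-methylbutanoic acid
Product: 18 target (5'-hydroxy-6'-[(2S)-2-methylbutanoyl]-8',8'-dimethyl-7'-oxo; 1R,4S,5R,9S), via enol ester 17 (not isolated)
Conditions: DCC (1.2 equiv), DMAP (0.3 equiv), CH2Cl2, 0→23 °C
Reagents that add atoms: none
Why: Steglich-type activation gives enol ester 17, and DMAP then shuttles the acyl group from oxygen to C6' (Fries-type O→C acyl shift, the standard route to 2-acylcyclohexane-1,3-diones), the only carbon flanked by both oxygenated carbons, giving the hydrogen-bonded triketone tautomer; the stereocenter of 16 is not touched, and low temperature with substoichiometric DMAP should limit its loss through ketene formation.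

**Compound list**

1 | methyl 4-methyl-3-oxopentanoate | CC(C)C(=O)CC(=O)OC | starting material
2 | paraformaldehyde (used as formaldehyde) | C=O | starting material
3 | (−)-β-caryophyllene, (1R,4E,9S) | C=C1CC/C=C(\C)CC[C@@H]2[C@@H]1CC2(C)C | starting material
4 | methyl 4-methyl-2-methylidene-3-oxopentanoate (transient 1-oxadiene) | C=C(C(=O)OC)C(=O)C(C)C | intermediate
5 | ring-B methyl ester: dihydropyran fused at C4–C5 of caryophyll-8(13)-ene (O on C4, CH2 on C5), 2'-isopropyl, 3'-CO2CH3, (1R,4S,5R,9S) | C=C1CC[C@@H]2CC(C(=O)OC)=C(C(C)C)O[C@@]2(C)CC[C@@H]2[C@@H]1CC2(C)C | intermediate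
6 | lithium 3'-carboxylate of 7 | C=C1CC[C@@H]2CC(C(=O)[O-])=C(C(C)C)O[C@@]2(C)CC[C@@H]2[C@@H]1CC2(C)C.[Li+] | intermediate
7 | ring-B 3'-carboxylic acid, 2'-isopropyl, (1R,4S,5R,9S) | C=C1CC[C@@H]2CC(C(=O)O)=C(C(C)C)O[C@@]2(C)CC[C@@H]2[C@@H]1CC2(C)C | intermediate
8 | ethoxyacetylene (ethoxyethyne) | C#COCC | starting material
9 | ring-B 3'-carbonyl chloride | C=C1CC[C@@H]2CC(C(=O)Cl)=C(C(C)C)O[C@@]2(C)CC[C@@H]2[C@@H]1CC2(C)C | intermediate
10 | vinylketene: C3' carries an exocyclic C=C=O, C2' an exocyclic isopropylidene | C=C1CC[C@@H]2CC(=C=O)C(=C(C)C)O[C@@]2(C)CC[C@@H]2[C@@H]1CC2(C)C | intermediate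
11 | spiro-cyclobutenone: 3-ethoxycyclobut-2-en-1-one whose C4 is C3' of ring B, C2' isopropylidene; spiro centre not defined | C=C1CC[C@@H]2CC3(C(=O)C=C3OCC)C(=C(C)C)O[C@@]2(C)CC[C@@H]2[C@@H]1CC2(C)C | intermediate
12 | (E)-dienylketene: C3'=C5'(OEt)–C6'H=C7'=O with C6' cis to C2', C2'=C8'Me2 | C=C1CC[C@@H]2C/C(=C(\OCC)C=C=O)C(=C(C)C)O[C@@]2(C)CC[C@@H]2[C@@H]1CC2(C)C | intermediate
13 | 5'-ethoxy dienone: ring C closed, 5'-OEt, 6'-H, 7'-oxo, 8',8'-dimethyl, (1R,4S,5R,9S) | C=C1CC[C@@H]2CC3=C(O[C@@]2(C)CC[C@@H]2[C@@H]1CC2(C)C)C(C)(C)C(=O)C=C3OCC | intermediate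
14 | sodium 5'-enolate of 15 | C=C1CC[C@@H]2CC3=C(O[C@@]2(C)CC[C@@H]2[C@@H]1CC2(C)C)C(C)(C)C(=O)C=C3[O-].[Na+] | intermediate
15 | 5'-hydroxy dienone (enol of the 5',7'-dione), 8',8'-dimethyl, (1R,4S,5R,9S) | C=C1CC[C@@H]2CC3=C(O[C@@]2(C)CC[C@@H]2[C@@H]1CC2(C)C)C(C)(C)C(=O)C=C3O | intermediate
16 | (S)-2-methylbutanoic acid | CC[C@H](C)C(=O)O | starting material
17 | 5'-O-[(2S)-2-methylbutanoyl] enol ester of 15 | C=C1CC[C@@H]2CC3=C(O[C@@]2(C)CC[C@@H]2[C@@H]1CC2(C)C)C(C)(C)C(=O)C=C3OC(=O)[C@@H](C)CC | intermediate
18 | target CNP0591516.1: 5'-hydroxy-6'-[(2S)-2-methylbutanoyl]-8',8'-dimethyl-7'-oxo, (1R,4S,5R,9S) | C=C1CC[C@@H]2CC3=C(O[C@@]2(C)CC[C@@H]2[C@@H]1CC2(C)C)C(C)(C)C(=O)C(C(=O)[C@@H](C)CC)=C3O | target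

**Step count and risks**

Total step count: 5. Longest linear sequence: 5 steps (1 and 3 to 18).

Steps most likely to fail:

1. Step 3. Removal of the hindered isopropyl methine hydrogen may be slow, and the vinylketene may be consumed by self-addition or by closure to a fused cyclobutenone before it meets the alkyne. The fallback closes the same C7'–C8' bond by an anionic route and sets out from acid 7 through its chloride 9. The lithium enolate of ethyl acetate (EtOAc, LiN(SiMe3)2, THF, −78 °C) should acylate on carbon to give β-keto ester F1. Triethyl orthoformate with catalytic pyridinium p-toluenesulfonate in EtOH should give (E)-β-ethoxy enoate F2, in which ring B is cis to the ester. LiN(iPr)2 in THF (−78→0 °C) then removes the isopropyl methine hydrogen at the end of the dienoate, and the carbanion closes on the ester carbonyl in a vinylogous Dieckmann condensation. This returns to the route at 13.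

2. Step 1. The transient oxadiene may add to itself or to a second molecule of 1 faster than it is captured by the alkene, and the cycloaddition is expected to take place mostly on the other alkene face. The fallback sets out from 3 and replaces 1 and 2 by methyl acrylate and isobutyraldehyde. A Baylis–Hillman reaction (DABCO, neat, 23 °C) gives allylic alcohol F3. Oxidation of F3 with Dess–Martin periodinane (NaHCO3, CH2Cl2, 0→40 °C) in the presence of excess 3 releases oxadiene 4 slowly under neutral, water-free conditions, and the route is rejoined at 5. The facial distribution stays under conformer control, so the two adducts are still separated at this stage.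

3. Step 4. Hydroxide may attack C2' and open ring B instead of displacing ethoxide at C5', or the addition may be too slow on the cross-conjugated dienone. The fallback sets out from 13 and cleaves the O–CH2 bond by SN2 dealkylation instead: LiI in 2,4,6-collidine at 120 °C should give lithium enolate F4 and iodoethane, and cold dilute HCl returns to the route at 15.

**Further compounds**

F1 | step 3 | ethyl 3-oxo-3-(ring-B-3'-yl)propanoate (β-keto ester; ring B as in 7) | C=C1CC[C@@H]2CC(C(=O)CC(=O)OCC)=C(C(C)C)O[C@@]2(C)CC[C@@H]2[C@@H]1CC2(C)C
F2 | step 3 | ethyl (E)-3-ethoxy-3-(ring-B-3'-yl)prop-2-enoate | C=C1CC[C@@H]2CC(/C(OCC)=C\C(=O)OCC)=C(C(C)C)O[C@@]2(C)CC[C@@H]2[C@@H]1CC2(C)C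
F3 | step 1 | methyl 3-hydroxy-4-methyl-2-methylidenepentanoate (racemic) | C=C(C(=O)OC)C(O)C(C)C
F4 | step 4 | lithium 5'-enolate of 15 | C=C1CC[C@@H]2CC3=C(O[C@@]2(C)CC[C@@H]2[C@@H]1CC2(C)C)C(C)(C)C(=O)C=C3[O-].[Li+]
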